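**Retrosynthetic overview**
1. The chain C4–C8 is read as 2-deoxy-D-ribose: sugar C1→C4, C2→C5 (the ring CH2), C3→C6 (carries O1), C4→C7 (free carbinol), C5→C8 (benzylic ether carbon). The erythro pair C6/C7 is imported as a group, and the pyranose ring is transposed into the dihydropyranone ring (ring oxygen changes from sugar O5 to sugar O3 = O1).
2. C2, C3 and the Z C3=C4 alkene come from a Z-selective Horner–Wadsworth–Emmons opening of the sugar lactol; the lactone bond O1–C2 closes last, when the C6/C7 acetonide is released by acid.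
3. C8–Ph: Felkin–Anh addition of PhMgBr to the C8 aldehyde. C8–O(aryl): Mitsunobu inversion with the 7-OH of (2S)-pinocembrin, giving the 7,8-threo ether.
4. Order of rings: flavanone rings purchased intact (chiral pool) → temporary dioxolane (step 1) → dihydropyranone (step 6).

Key step: step 2

Remark: commercial (–)-pinocembrin is taken as the (2S) enantiomer; 2-deoxy-D-ribose is taken to react through its pyranose form, whose 3-OH/4-OH pair is the only cis-vicinal diol.

**Step 1**
Reactants: 1 2-deoxy-D-ribose (pyranose form); 2 2-methoxypropene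
Product: 3 3,4-O-isopropylidene-2-deoxy-D-erythro-pentopyranose (anomer mixture)
Conditions: 2 (1.2 equiv), PPTS (cat.), DMF, 0 °C → rt
Reagents that add atoms: 2-methoxypropene (2), COC(C)=C
Why: Acid-catalysed acetalisation with an enol ether (transketalisation) should take place on the only cis-vicinal diol of the pyranose (3-OH/4-OH) and leave the anomeric OH free; no stereocentre is created apart from the mobile anomeric one.

**Step 2**
Reactants: 3 3,4-O-isopropylidene-2-deoxy-D-erythro-pentopyranose; 4 ethyl [bis(2-methylphenoxy)phosphoryl]acetate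
Product: 6 ethyl (2Z)-4-[(4S,5R)-5-(hydroxymethyl)-2,2-dimethyl-1,3-dioxolan-4-yl]but-2-enoate, via open-chain hydroxy aldehyde 5 (not isolated)
Conditions: 4 (1.2 equiv), NaH (1.15 equiv), THF, 0 °C; then 3, –20 → 0 °C; aq. NH4Cl
Reagents that add atoms: ethyl [bis(2-methylphenoxy)phosphoryl]acetate (4), CCOC(=O)CP(=O)(Oc1ccccc1C)Oc1ccccc1C
Why: The lactol is in ring–chain equilibrium with hydroxy aldehyde 5, which the sodium salt of the diaryl phosphonoacetate intercepts in a Horner–Wadsworth–Emmons reaction; the electron-poor aryloxy groups make collapse of the first-formed syn adduct faster than its equilibration, so the (Z)-enoate should result. The closest known reaction type is the Z-selective (Ando or Still–Gennari) olefination of sugar lactols, together with the long-known Wittig opening of this same acetonide with stabilised ylides. No ring is closed here: the pyranose C1–O5 bond is opened and C2–C3 are appended, which turns sugar C1–C5 into C4–C8 and programmes the later 6-exo-trig lactonisation of O6 onto C2 (step 6), possible only for the Z alkene. No new stereocentre is formed: C6 and C7 are sugar C3 and C4 and are not epimerisable under these conditions, and the only new stereo-element, the C3=C4 geometry, is reagent-controlled. The step needs Z over E selectivity and must avoid oxa-Michael addition of the freed C8–OH to the enoate; using only one equivalent of phosphonate anion (so the hydroxyl stays protonated), low temperature and a prompt quench should secure this.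

**Step 3**
Reactants: 6 ethyl (2Z)-4-[(4S,5R)-5-(hydroxymethyl)-2,2-dimethyl-1,3-dioxolan-4-yl]but-2-enoate
Product: 7 ethyl (2Z)-4-[(4S,5S)-5-formyl-2,2-dimethyl-1,3-dioxolan-4-yl]but-2-enoate
Conditions: Dess–Martin periodinane, CH2Cl2, 0 °C → rt; used crude
Reagents that add atoms: none
Why: Dess–Martin oxidation of the primary alcohol is near-neutral and non-epimerising, so the α-alkoxy aldehyde should keep C7 and the (Z)-enoate should be untouched.

**Step 4**
Reactants: 7 ethyl (2Z)-4-[(4S,5S)-5-formyl-2,2-dimethyl-1,3-dioxolan-4-yl]but-2-enoate; 8 phenylmagnesium bromide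
Product: 9 ethyl (2Z)-4-[(4S,5R)-5-[(R)-hydroxy(phenyl)methyl]-2,2-dimethyl-1,3-dioxolan-4-yl]but-2-enoate
Conditions: 8 (1.2 equiv), THF, –78 °C; aq. NH4Cl
Reagents that add atoms: phenylmagnesium bromide (8), Br[Mg]c1ccccc1
Why: Grignard addition is chemoselective for the aldehyde over the enoate at –78 °C, and polar Felkin–Anh control by the α-dioxolane oxygen (attack anti to the C7–O bond, past H rather than C6) should give the 7,8-anti (erythro) alcohol, i.e. (R) at the new C8 centre.

**Step 5**
Reactants: 9 ethyl (2Z)-4-[(4S,5R)-5-[(R)-hydroxy(phenyl)methyl]-2,2-dimethyl-1,3-dioxolan-4-yl]but-2-enoate; 10 (2S)-pinocembrin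
Product: 11 ethyl (2Z)-4-[(4S,5S)-5-[(S)-{[(2S)-5-hydroxy-4-oxo-2-phenyl-3,4-dihydro-2H-chromen-7-yl]oxy}(phenyl)methyl]-2,2-dimethyl-1,3-dioxolan-4-yl]but-2-enoate
Conditions: 10 (1.2 equiv), PPh3, DIAD, THF, 0 °C → rt
Reagents that add atoms: none
Why: Mitsunobu etherification: the acidic 7-OH of 10 (the 5-OH is locked in a hydrogen bond to C4=O) should displace the alkoxyphosphonium ion in an SN2 step, inverting C8 from (R) to (S) and so setting the 7,8-threo relationship, while the neutral conditions leave flavanone C2 and the Z-enoate alone.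

**Step 6**
Reactants: 11 ethyl (2Z)-4-[(4S,5S)-5-[(S)-{[(2S)-5-hydroxy-4-oxo-2-phenyl-3,4-dihydro-2H-chromen-7-yl]oxy}(phenyl)methyl]-2,2-dimethyl-1,3-dioxolan-4-yl]but-2-enoate
Product: 13 (6S)-6-[(1S,2S)-1-hydroxy-2-{[(2S)-5-hydroxy-4-oxo-2-phenyl-3,4-dihydro-2H-chromen-7-yl]oxy}-2-phenylethyl]-5,6-dihydro-2H-pyran-2-one, via dihydroxy (Z)-enoate 12 (not isolated)
Conditions: AcOH–H2O (4:1), 60 °C; then azeotropic concentration (PhMe)
Reagents that add atoms: none
Why: Acid-catalysed acetal hydrolysis frees the C6/C7 diol, and the (Z)-δ-hydroxy ester should then lactonise on O6 (6-exo-trig acyl substitution) to the conjugated six-membered lactone in preference to a seven-membered ring on O7; no stereocentre is touched, and the flavanone and the benzylic aryl ether should be stable to aqueous acetic acid.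

**Compound list**
1 | 2-deoxy-D-ribose (pyranose form) | OC1C[C@H](O)[C@H](O)CO1 | starting material
2 | 2-methoxypropene | COC(C)=C | starting material
3 | 3,4-O-isopropylidene-2-deoxy-D-erythro-pentopyranose | OC1C[C@@H]2OC(C)(C)O[C@@H]2CO1 | intermediate
4 | ethyl [bis(2-methylphenoxy)phosphoryl]acetate | CCOC(=O)CP(=O)(Oc1ccccc1C)Oc1ccccc1C | starting material
5 | 2-[(4S,5R)-5-(hydroxymethyl)-2,2-dimethyl-1,3-dioxolan-4-yl]acetaldehyde | O=CC[C@@H]1OC(C)(C)O[C@@H]1CO | intermediate
6 | ethyl (2Z)-4-[(4S,5R)-5-(hydroxymethyl)-2,2-dimethyl-1,3-dioxolan-4-yl]but-2-enoate | CCOC(=O)/C=C\C[C@@H]1OC(C)(C)O[C@@H]1CO | intermediate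
7 | ethyl (2Z)-4-[(4S,5S)-5-formyl-2,2-dimethyl-1,3-dioxolan-4-yl]but-2-enoate | CCOC(=O)/C=C\C[C@@H]1OC(C)(C)O[C@@H]1C=O | intermediate
8 | phenylmagnesium bromide | Br[Mg]c1ccccc1 | starting material
9 | ethyl (2Z)-4-[(4S,5R)-5-[(R)-hydroxy(phenyl)methyl]-2,2-dimethyl-1,3-dioxolan-4-yl]but-2-enoate | CCOC(=O)/C=C\C[C@@H]1OC(C)(C)O[C@@H]1[C@H](O)c1ccccc1 | intermediate
10 | (2S)-pinocembrin, (2S)-5,7-dihydroxy-2-phenyl-2,3-dihydro-4H-chromen-4-one | Oc1cc(O)c2c(c1)O[C@H](c1ccccc1)CC2=O | starting material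
11 | ethyl (2Z)-4-[(4S,5S)-5-[(S)-{[(2S)-5-hydroxy-4-oxo-2-phenyl-3,4-dihydro-2H-chromen-7-yl]oxy}(phenyl)methyl]-2,2-dimethyl-1,3-dioxolan-4-yl]but-2-enoate | CCOC(=O)/C=C\C[C@@H]1OC(C)(C)O[C@@H]1[C@@H](Oc1cc(O)c2c(c1)O[C@H](c1ccccc1)CC2=O)c1ccccc1 | intermediate
12 | ethyl (2Z,5S,6S,7S)-5,6-dihydroxy-7-{[(2S)-5-hydroxy-4-oxo-2-phenyl-3,4-dihydro-2H-chromen-7-yl]oxy}-7-phenylhept-2-enoate | CCOC(=O)/C=C\C[C@H](O)[C@H](O)[C@@H](Oc1cc(O)c2c(c1)O[C@H](c1ccccc1)CC2=O)c1ccccc1 | intermediate
13 | (6S)-6-[(1S,2S)-1-hydroxy-2-{[(2S)-5-hydroxy-4-oxo-2-phenyl-3,4-dihydro-2H-chromen-7-yl]oxy}-2-phenylethyl]-5,6-dihydro-2H-pyran-2-one | O=C1C=CC[C@@H]([C@H](O)[C@@H](Oc2cc(O)c3c(c2)O[C@H](c2ccccc2)CC3=O)c2ccccc2)O1 | target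

Total step count: 6. Longest linear sequence: 6 steps (1 → 13).

**Steps most likely to fail, each with a fallback**

Step 4 – poor facial selectivity in the addition to the α-alkoxy aldehyde (Felkin–Anh and competing modes close in energy), or partial attack on the enoate. The fallback replaces carbon-nucleophile addition under Felkin control by hydride delivery under chelate control. It sets out from 9 as obtained in step 4 (epimer mixture at C8). Dess–Martin oxidation should converge both epimers to the phenyl ketone ethyl (2Z)-4-[(4S,5S)-5-benzoyl-2,2-dimethyl-1,3-dioxolan-4-yl]but-2-enoate F1. Reduction of F1 with Zn(BH4)2 in Et2O at –20 °C through the five-membered zinc chelate between the ketone and the α-dioxolane oxygen should deliver hydride from the face next to H and give the 7,8-anti alcohol. The fallback comes back to the route at 9.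

Step 5 – ionisation of the activated benzylic alcohol instead of direct displacement (loss of configuration at C8), or stalled displacement at the hindered α-oxygenated centre. The fallback closes the lactone first and makes the ether by opening a cyclic sulfate. It sets out from 9. Aqueous acetic acid (as in step 6) should give the lactone diol (6S)-6-[(1R,2R)-1,2-dihydroxy-2-phenylethyl]-5,6-dihydro-2H-pyran-2-one F2. SOCl2/Et3N should give the cyclic sulfite (6S)-6-[(4S,5R)-2-oxido-5-phenyl-1,3,2-dioxathiolan-4-yl]-5,6-dihydro-2H-pyran-2-one F3. Catalytic RuCl3 with NaIO4 should oxidise it to the cyclic sulfate (6S)-6-[(4S,5R)-2,2-dioxido-5-phenyl-1,3,2-dioxathiolan-4-yl]-5,6-dihydro-2H-pyran-2-one F4. The caesium phenoxide of 10 (Cs2CO3, DMF, rt) should open this far more reactive electrophile at the benzylic carbon with inversion to the sulfate monoester caesium (1S,2S)-2-{[(2S)-5-hydroxy-4-oxo-2-phenyl-3,4-dihydro-2H-chromen-7-yl]oxy}-1-[(2S)-6-oxo-3,6-dihydro-2H-pyran-2-yl]-2-phenylethyl sulfate F5. Hydrolysis with catalytic H2SO4 in THF–H2O brings the fallback back to the route at 13.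

Step 2 – loss of Z geometry in the olefination, or conjugate addition of the liberated C8 hydroxyl to the new enoate. The fallback fixes the geometry before any enoate exists. It sets out from 3. Stork–Zhao iodo-olefination (iodomethyltriphenylphosphonium iodide, NaHMDS, THF–DMPU, –78 °C) should give the vinyl iodide [(4R,5S)-5-[(2Z)-3-iodoprop-2-en-1-yl]-2,2-dimethyl-1,3-dioxolan-4-yl]methanol F6. Stereoretentive palladium-catalysed ethoxycarbonylation (PdCl2(PPh3)2, CO 1 atm, EtOH, Et3N, 50 °C) should then give the Z-enoate. The fallback comes back to the route at 6.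

**Further compounds**
F1 | step 4 | ethyl (2Z)-4-[(4S,5S)-5-benzoyl-2,2-dimethyl-1,3-dioxolan-4-yl]but-2-enoate | CCOC(=O)/C=C\C[C@@H]1OC(C)(C)O[C@@H]1C(=O)c1ccccc1
F2 | step 5 | (6S)-6-[(1R,2R)-1,2-dihydroxy-2-phenylethyl]-5,6-dihydro-2H-pyran-2-one | O=C1C=CC[C@@H]([C@H](O)[C@H](O)c2ccccc2)O1
F3 | step 5 | (6S)-6-[(4S,5R)-2-oxido-5-phenyl-1,3,2-dioxathiolan-4-yl]-5,6-dihydro-2H-pyran-2-one | O=C1C=CC[C@@H]([C@@H]2OS(=O)O[C@@H]2c2ccccc2)O1
F4 | step 5 | (6S)-6-[(4S,5R)-2,2-dioxido-5-phenyl-1,3,2-dioxathiolan-4-yl]-5,6-dihydro-2H-pyran-2-one | O=C1C=CC[C@@H]([C@@H]2OS(=O)(=O)O[C@@H]2c2ccccc2)O1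
F5 | step 5 | caesium (1S,2S)-2-{[(2S)-5-hydroxy-4-oxo-2-phenyl-3,4-dihydro-2H-chromen-7-yl]oxy}-1-[(2S)-6-oxo-3,6-dihydro-2H-pyran-2-yl]-2-phenylethyl sulfate | O=C1C=CC[C@@H]([C@H](OS(=O)(=O)[O-])[C@@H](Oc2cc(O)c3c(c2)O[C@H](c2ccccc2)CC3=O)c2ccccc2)O1.[Cs+]
F6 | step 2 | [(4R,5S)-5-[(2Z)-3-iodoprop-2-en-1-yl]-2,2-dimethyl-1,3-dioxolan-4-yl]methanol | I/C=C\C[C@@H]1OC(C)(C)O[C@@H]1CO
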